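**Retrosynthetic overview**
1. The target is cut at the CH=/CH2 bond between the two chain alkenes: a "west" (E)-alkenyl iodide (ring plus four chain carbons) and an "east" homoallylzinc that already carries the butenolide (Negishi sp2–sp3 coupling).
2. The west iodide comes from Zr-catalysed methylalumination/iodination of a ring-butyne, made from the ring-ethanol via its iodide and lithium acetylide.
3. The ring-ethanol comes from Ni-catalysed CH3-for-O exchange on a bicyclic enol ether. That ether arises by a hydrogen-atom-transfer-triggered 1,2-alkyl shift that expands a spiro cyclopentane to the cyclohexene; the oxolane tether fixes the quaternary centre.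
4. The spiro ether comes from (R)-2-methylcyclopentanone (asymmetric hydroboration of 1-methylcyclopentene, then oxidation) and the dianion of 3-bromobut-3-en-1-ol, closed by tosylation.
5. The east piece comes from but-3-yn-1-ol (methylalumination/vinylation), 9-BBN/B-alkyl Suzuki coupling with 4-bromofuran-2(5H)-one, and iodination. Ring order: cyclopentane (bought) → spiro oxolane → cyclohexene by expansion → oxolane opened; the butenolide ring is bought.

Assumption: the SMILES is taken literally (R at both ring stereocentres, i.e. ring methyls trans and side chain cis to the secondary methyl; E,E chain), and IpcBH2 made from (−)-α-pinene is taken to give the (1R,2R) alcohol (the reagent from (+)-α-pinene gives (1S,2S)).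

**Route**

Step 1
Reactants: 1 1-methylcyclopent-1-ene
Product: 3 (1R,2R)-2-methylcyclopentan-1-ol, via dialkylborane 2 (not isolated)
Conditions: (+)-IpcBH2 [from (−)-α-pinene], Et2O, −25 °C, 24 h (2 crystallises, supernatant removed in the flask); then NaOH, 30% H2O2, 0→40 °C
Reagents that add atoms: hydrogen peroxide, OO
Why: Brown asymmetric hydroboration adds H–B syn and anti-Markovnikov from the face chosen by the isopinocampheyl group, setting both carbons (B trans to CH3); crystallisation of 2 raises the ee from about 66% to ≥98%, and B→O oxidation proceeds with retention.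

Step 2
Reactants: 3 (1R,2R)-2-methylcyclopentan-1-ol
Product: 4 (2R)-2-methylcyclopentan-1-one
Conditions: TPAP (5 mol %), NMO (1.5 equiv), 4 Å MS, CH2Cl2, 0→25 °C
Reagents that add atoms: none
Why: Ley–Griffith oxidation under neutral conditions gives the ketone without enolising the α-methyl stereocentre.

Step 3
Reactants: 4 (2R)-2-methylcyclopentan-1-one; 5 3-bromobut-3-en-1-ol
Product: 9 (5S,6R)-6-methyl-4-methylidene-1-oxaspiro[4.4]nonane, via dilithio dianion 6 (not isolated), via dilithium dialkoxide 7 (not isolated), via monotosylate 8 (not isolated)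
Conditions: 5, n-BuLi (1.0 equiv) then t-BuLi (2.0 equiv), Et2O, −78 °C; LaCl3·2LiCl (0.3 equiv), 4, THF, −78 °C; then TsCl (1.05 equiv), −78→40 °C
Reagents that add atoms: none
Why: Br/Li exchange gives the alkenyllithium, whose 1,2-addition to the ketone occurs anti to the α-methyl (O ends cis to CH3, setting the spiro carbon), and the tertiary alkoxide then closes the oxolane by intramolecular Williamson displacement of the primary tosylate.

Step 4
Reactants: 9 (5S,6R)-6-methyl-4-methylidene-1-oxaspiro[4.4]nonane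
Product: 11 (3aR,4R)-3a,4-dimethyl-2,3,3a,4,5,6-hexahydro-1-benzofuran, via oxocarbenium salt 10 (not isolated)
Conditions: Co(salen) (5 mol %), N-fluoro-2,4,6-trimethylpyridinium BF4 (1.3 equiv), PhSiH3 (1.2 equiv), PhCF3, 0→25 °C; Et3N quench
Reagents that add atoms: none
Why: Proposed new method: Co–H hydrogen-atom transfer to the 1,1-disubstituted alkene followed by radical–polar crossover gives a tertiary cation at C4 held inside the oxolane, the better-migrating neighbour C6 (CHMe, not C9 CH2) shifts 1,2 onto it with retention (cyclopentane→cyclohexane ring expansion) because the ether oxygen takes up the charge as oxocarbenium 10, and collidine deprotonation gives the enol ether; since the tether keeps the CH2CH2O arm on the oxygen side, the new quaternary centre forms with that arm cis and CH3 trans to the C4 methyl; closest known reaction: Co(salen)-catalysed HAT-initiated radical–polar crossover semipinacol rearrangement of tertiary allylic alcohols.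

Step 5
Reactants: 11 (3aR,4R)-3a,4-dimethyl-2,3,3a,4,5,6-hexahydro-1-benzofuran
Product: 12 2-[(1R,6R)-1,2,6-trimethylcyclohex-2-en-1-yl]ethan-1-ol
Conditions: MeMgBr (3 equiv), NiCl2(PPh3)2 (10 mol %), PhMe, 80 °C; aq. NH4Cl
Reagents that add atoms: methylmagnesium bromide, C[Mg]Br
Why: Wenkert–Kocienski nickel-catalysed cross-coupling inserts Ni(0) into the enol-ether C(sp2)–O bond and transfers CH3, giving the trisubstituted ring alkene and freeing the primary alkoxide without touching a stereocentre.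

Step 6
Reactants: 12 2-[(1R,6R)-1,2,6-trimethylcyclohex-2-en-1-yl]ethan-1-ol
Product: 13 (5R,6R)-6-(2-iodoethyl)-1,5,6-trimethylcyclohex-1-ene
Conditions: I2, PPh3, imidazole, CH2Cl2, 0→25 °C
Reagents that add atoms: iodine, II
Why: Appel iodination of an unhindered primary alcohol.

Step 7
Reactants: 13 (5R,6R)-6-(2-iodoethyl)-1,5,6-trimethylcyclohex-1-ene
Product: 14 (5R,6R)-6-(but-3-yn-1-yl)-1,5,6-trimethylcyclohex-1-ene
Conditions: LiC≡CH·H2NCH2CH2NH2 (2.5 equiv), DMSO, 15→25 °C
Reagents that add atoms: lithium acetylide ethylenediamine complex, [Li]C#C.NCCN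
Why: SN2 alkynylation of a primary iodide whose only β-hydrogens are neopentyl-type, so E2 is slow.

Step 8
Reactants: 14 (5R,6R)-6-(but-3-yn-1-yl)-1,5,6-trimethylcyclohex-1-ene
Product: 16 (5R,6R)-6-[(3E)-4-iodo-3-methylbut-3-en-1-yl]-1,5,6-trimethylcyclohex-1-ene, via alkenylalane 15 (not isolated)
Conditions: Me3Al (2.5 equiv), Cp2ZrCl2 (0.25 equiv), ClCH2CH2Cl, 0→25 °C; then I2, THF, −30→0 °C
Reagents that add atoms: trimethylaluminium, C[Al](C)C; iodine, II
Why: Negishi Zr-catalysed methylalumination is a syn carbometalation placing Al on the terminal carbon, and iodinolysis with retention gives the E-trisubstituted alkenyl iodide; the ring alkene is inert.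

Step 9
Reactants: 17 but-3-yn-1-ol; 18 bromoethene
Product: 20 (3E)-3-methylhexa-3,5-dien-1-ol, via alkenylalane 19 (not isolated)
Conditions: 17, Me3Al (3 equiv), Cp2ZrCl2 (0.25 equiv), CH2Cl2, 0→25 °C; then 18, ZnCl2 (0.3 equiv), Pd(PPh3)4 (3 mol %), THF, 25 °C
Reagents that add atoms: trimethylaluminium, C[Al](C)C
Why: Negishi methylalumination of the alkynol (as its O-aluminate) followed by Pd/Zn-catalysed alkenyl–alkenyl cross-coupling with retention gives the E-diene.

Step 10
Reactants: 20 (3E)-3-methylhexa-3,5-dien-1-ol; 21 4-bromofuran-2(5H)-one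
Product: 23 4-[(3E)-6-hydroxy-4-methylhex-3-en-1-yl]furan-2(5H)-one, via alkylborane 22 (not isolated)
Conditions: 20, 9-BBN dimer (1.1 equiv), THF, 0→25 °C; then 21, PdCl2(dppf) (5 mol %), AsPh3 (10 mol %), K3PO4 (3 M aq.), DMF, 25 °C
Reagents that add atoms: none
Why: 9-BBN hydroborates only the monosubstituted end of the diene (boron on the terminal carbon), and B-alkyl Suzuki–Miyaura coupling with the β-bromobutenolide forms the CH2–C4 bond while leaving the trisubstituted alkene untouched.

Step 11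
Reactants: 23 4-[(3E)-6-hydroxy-4-methylhex-3-en-1-yl]furan-2(5H)-one
Product: 24 4-[(3E)-6-iodo-4-methylhex-3-en-1-yl]furan-2(5H)-one
Conditions: I2, PPh3, imidazole, CH2Cl2, 0 °C
Reagents that add atoms: iodine, II
Why: Appel iodination; the neutral conditions spare the butenolide.

Step 12
Reactants: 24 4-[(3E)-6-iodo-4-methylhex-3-en-1-yl]furan-2(5H)-one; 16 (5R,6R)-6-[(3E)-4-iodo-3-methylbut-3-en-1-yl]-1,5,6-trimethylcyclohex-1-ene
Product: 26 4-[(3E,7E)-4,8-dimethyl-10-[(1R,6R)-1,2,6-trimethylcyclohex-2-en-1-yl]deca-3,7-dien-1-yl]furan-2(5H)-one, via alkylzinc iodide 25 (not isolated)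
Conditions: 24, Zn dust (2 equiv), LiCl, THF, 40 °C; then 16, PdCl2(dppf) (5 mol %), THF, 25→40 °C
Reagents that add atoms: none
Why: Direct zinc insertion tolerates the lactone, and Negishi sp3–sp2 coupling of the homoallylzinc with the alkenyl iodide proceeds with retention of the E geometry to give the target.

**Compound list**
1 | 1-methylcyclopent-1-ene | CC1=CCCC1 | starting material
2 | (+)-isopinocampheyl[(1R,2R)-2-methylcyclopentyl]borane | C[C@@H]1[C@@H](B[C@@H]2CCC[C@H]2C)C[C@H]2C[C@@H]1C2(C)C | intermediate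
3 | (1R,2R)-2-methylcyclopentan-1-ol | C[C@@H]1CCC[C@H]1O | intermediate
4 | (2R)-2-methylcyclopentan-1-one | C[C@@H]1CCCC1=O | intermediate
5 | 3-bromobut-3-en-1-ol | OCCC(Br)=C | starting material
6 | lithium 3-lithiobut-3-en-1-olate | [Li]OCCC([Li])=C | intermediate
7 | dilithium salt of (1S,2R)-1-(4-hydroxybut-1-en-2-yl)-2-methylcyclopentan-1-ol | C[C@@H]1CCC[C@@]1(O[Li])C(=C)CCO[Li] | intermediate
8 | lithium (1S,2R)-2-methyl-1-[4-(tosyloxy)but-1-en-2-yl]cyclopentan-1-olate | C[C@@H]1CCC[C@@]1(O[Li])C(=C)CCOS(=O)(=O)c1ccc(C)cc1 | intermediate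
9 | (5S,6R)-6-methyl-4-methylidene-1-oxaspiro[4.4]nonane | C[C@@H]1CCC[C@]12OCCC2=C | intermediate
10 | (3aR,4R)-3a,4-dimethyl-3,3a,4,5,6,7-hexahydro-2H-1-benzofuran-1-ium tetrafluoroborate | C[C@@H]1CCCC2=[O+]CC[C@]12C.F[B-](F)(F)F | intermediate
11 | (3aR,4R)-3a,4-dimethyl-2,3,3a,4,5,6-hexahydro-1-benzofuran | C[C@@H]1CCC=C2OCC[C@]12C | intermediate
12 | 2-[(1R,6R)-1,2,6-trimethylcyclohex-2-en-1-yl]ethan-1-ol | CC1=CCC[C@@H](C)[C@@]1(C)CCO | intermediate
13 | (5R,6R)-6-(2-iodoethyl)-1,5,6-trimethylcyclohex-1-ene | CC1=CCC[C@@H](C)[C@@]1(C)CCI | intermediate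
14 | (5R,6R)-6-(but-3-yn-1-yl)-1,5,6-trimethylcyclohex-1-ene | CC1=CCC[C@@H](C)[C@@]1(C)CCC#C | intermediate
15 | dimethyl{(1E)-2-methyl-4-[(1R,6R)-1,2,6-trimethylcyclohex-2-en-1-yl]but-1-en-1-yl}alumane | CC1=CCC[C@@H](C)[C@@]1(C)CC/C(C)=C/[Al](C)C | intermediate
16 | (5R,6R)-6-[(3E)-4-iodo-3-methylbut-3-en-1-yl]-1,5,6-trimethylcyclohex-1-ene | CC1=CCC[C@@H](C)[C@@]1(C)CC/C(C)=C/I | intermediate
17 | but-3-yn-1-ol | C#CCCO | starting material
18 | bromoethene | C=CBr | starting material
19 | [(3E)-4-(dimethylalumanyl)-3-methylbut-3-en-1-yl]oxy(dimethyl)alumane | C[Al](C)OCC/C(C)=C/[Al](C)C | intermediate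
20 | (3E)-3-methylhexa-3,5-dien-1-ol | OCC/C(C)=C/C=C | intermediate
21 | 4-bromofuran-2(5H)-one | BrC1=CC(=O)OC1 | starting material
22 | 9-{(3E)-6-[(9-borabicyclo[3.3.1]nonan-9-yl)oxy]-4-methylhex-3-en-1-yl}-9-borabicyclo[3.3.1]nonane | O(CC/C(C)=C/CCB1C2CCCC1CCC2)B1C2CCCC1CCC2 | intermediate
23 | 4-[(3E)-6-hydroxy-4-methylhex-3-en-1-yl]furan-2(5H)-one | OCC/C(C)=C/CCC1=CC(=O)OC1 | intermediate
24 | 4-[(3E)-6-iodo-4-methylhex-3-en-1-yl]furan-2(5H)-one | ICC/C(C)=C/CCC1=CC(=O)OC1 | intermediate
25 | iodo[(3E)-3-methyl-6-(5-oxo-2,5-dihydrofuran-3-yl)hex-3-en-1-yl]zinc | I[Zn]CC/C(C)=C/CCC1=CC(=O)OC1 | intermediate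
26 | 4-[(3E,7E)-4,8-dimethyl-10-[(1R,6R)-1,2,6-trimethylcyclohex-2-en-1-yl]deca-3,7-dien-1-yl]furan-2(5H)-one | CC1=CCC[C@@H](C)[C@@]1(C)CC/C(C)=C/CC/C(C)=C/CCC1=CC(=O)OC1 | target

**Totals**
Total step count: 12. Longest linear sequence: 9 (steps 1–8, then 12); steps 9–11 form the second branch.

**Three steps most likely to fail**

Step 4 (the proposed new ring expansion). Possible failures are migration of C9 instead of C6, hydride reduction of oxocarbenium 10 by the silane before deprotonation, or further HAT chemistry on the enol ether product. The fallback uses known chemistry and sets out from 9: Mukaiyama hydration (Mn(dpm)3, PhSiH3, O2, i-PrOH) gives the tertiary alcohol (5S,6R)-4,6-dimethyl-1-oxaspiro[4.4]nonan-4-ol F1 as both C4 epimers. F1 is ionised with BF3·OEt2 in CH2Cl2 at −78 °C, a classical acid pinacol-type ring expansion of a β-alkoxy carbinol through the same tethered cation and therefore with the same stereochemical course. An Et3N quench brings it back to the route at 11.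

Step 5 (Ni-catalysed methylation of an enol ether next to a quaternary carbon). Oxidative addition may be too slow. The fallback sets out from 11: hydrolysis (1 M HCl, THF) gives (2R,3R)-2-(2-hydroxyethyl)-2,3-dimethylcyclohexan-1-one F2, and silylation (TBSCl, imidazole) gives (2R,3R)-2-{2-[(tert-butyldimethylsilyl)oxy]ethyl}-2,3-dimethylcyclohexan-1-one F3. Enol triflate formation (KHMDS, PhNTf2; only C6 can enolise) gives (5R,6R)-6-{2-[(tert-butyldimethylsilyl)oxy]ethyl}-5,6-dimethylcyclohex-1-en-1-yl trifluoromethanesulfonate F4. Iron-catalysed methylation (MeMgBr, Fe(acac)3, THF/NMP) gives tert-butyldimethyl{2-[(1R,6R)-1,2,6-trimethylcyclohex-2-en-1-yl]ethoxy}silane F5, and TBAF returns to the route at 12.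

Step 10 (diene hydroboration and B-alkyl Suzuki coupling with a base-sensitive bromobutenolide). The risks are boron placement on the diene and lactone opening by the aqueous base. The fallback sets out from 17: silylation gives (but-3-yn-1-yloxy)(tert-butyl)dimethylsilane F6. Methylalumination, then n-BuLi and ethylene oxide (alkenylalanate opening) gives (3E)-6-[(tert-butyldimethylsilyl)oxy]-4-methylhex-3-en-1-ol F7, and Appel iodination gives tert-butyl{[(3E)-6-iodo-3-methylhex-3-en-1-yl]oxy}dimethylsilane F8. Zinc insertion and Negishi coupling with 21 gives 4-[(3E)-6-[(tert-butyldimethylsilyl)oxy]-4-methylhex-3-en-1-yl]furan-2(5H)-one F9, and HF·pyridine returns to the route at 23.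

**Further compounds**
F1 | step 4 | (5S,6R)-4,6-dimethyl-1-oxaspiro[4.4]nonan-4-ol (C4 epimers) | C[C@@H]1CCC[C@]12OCCC2(C)O
F2 | step 5 | (2R,3R)-2-(2-hydroxyethyl)-2,3-dimethylcyclohexan-1-one | O=C1CCC[C@@H](C)[C@@]1(C)CCO
F3 | step 5 | (2R,3R)-2-{2-[(tert-butyldimethylsilyl)oxy]ethyl}-2,3-dimethylcyclohexan-1-one | O=C1CCC[C@@H](C)[C@@]1(C)CCO[Si](C)(C)C(C)(C)C
F4 | step 5 | (5R,6R)-6-{2-[(tert-butyldimethylsilyl)oxy]ethyl}-5,6-dimethylcyclohex-1-en-1-yl trifluoromethanesulfonate | O=S(=O)(OC1=CCC[C@@H](C)[C@@]1(C)CCO[Si](C)(C)C(C)(C)C)C(F)(F)F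
F5 | step 5 | tert-butyldimethyl{2-[(1R,6R)-1,2,6-trimethylcyclohex-2-en-1-yl]ethoxy}silane | CC1=CCC[C@@H](C)[C@@]1(C)CCO[Si](C)(C)C(C)(C)C
F6 | step 10 | (but-3-yn-1-yloxy)(tert-butyl)dimethylsilane | C#CCCO[Si](C)(C)C(C)(C)C
F7 | step 10 | (3E)-6-[(tert-butyldimethylsilyl)oxy]-4-methylhex-3-en-1-ol | OCC/C=C(\C)CCO[Si](C)(C)C(C)(C)C
F8 | step 10 | tert-butyl{[(3E)-6-iodo-3-methylhex-3-en-1-yl]oxy}dimethylsilane | ICC/C=C(\C)CCO[Si](C)(C)C(C)(C)C
F9 | step 10 | 4-[(3E)-6-[(tert-butyldimethylsilyl)oxy]-4-methylhex-3-en-1-yl]furan-2(5H)-one | CC(C)(C)[Si](C)(C)OCC/C(C)=C/CCC1=CC(=O)OC1
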